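**Retrosynthetic overview**
1. Target 31 ⇐ acetylation of macrocyclic C9 alcohol 30 ⇐ C9–C10 bond by a new catalytic asymmetric nickel/chromium alkenylation of iodo-dienoate aldehyde 29; this closes the 10-membered ring last.
2. 29 ⇐ C10=C1 by iodo-Wittig olefination of a (Z)-enal; C8 ester by Mitsunobu inversion with epoxy acid 3 (from tiglyl alcohol by Sharpless epoxidation and oxidation).
3. α-Methylene lactone and C7–C8 bond ⇐ zinc Barbier allylation of bromomethyl butenolide 18 with aldehyde 19; butenolide ⇐ ring-closing metathesis of acrylate ester 17.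
4. C4–C6 triad ⇐ ProPhenol alkynylation of enal 9 (C6), then hydroxyl-directed threo epoxidation (C4, C5); one Lindlar reduction turns both alkynes into the vinyl group and the (Z)-alkene.
5. Enal 9 ⇐ ethyl 3-oxobutanoate via (E)-enol triflate and Sonogashira coupling. Ring order: oxiranes (steps 1 and 8), butenolide (step 12, becoming the α-methylene lactone in step 13), 10-membered carbocycle (step 20).

Assumption: (S,S)-ProPhenol is taken to deliver the alkynyl group to the Si face of enal 9; if its sense of induction is the opposite, (R,R)-ProPhenol is used and nothing else changes.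
Assumption: the zinc Barbier step 13 is taken to follow the closed chair transition state, which gives the 8R alcohol; step 14 is therefore an inverting esterification.
Labels: C1–C15 are the germacrane positions of the target (C4/C5 oxirane, C6 lactone CH–O, C7 ring fusion, C8 epoxy ester, C9 acetate, C10 ester-bearing alkene carbon, C11–C13 methylene lactone, C14 CO2Me, C15 methyl). TBSO = tert-butyldimethylsilyloxy, PMBO = (4-methoxybenzyl)oxy.

**Route**

Step 1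
Reactants: 1 (E)-2-methylbut-2-en-1-ol
Product: 2 [(2R,3R)-2,3-dimethyloxiran-2-yl]methanol
Conditions: Ti(OiPr)4 (10 mol %), D-(−)-diethyl tartrate (12 mol %), tBuOOH, CH2Cl2, −20 °C
Reagents that add atoms: tert-butyl hydroperoxide, CC(C)(C)OO
Why: Sharpless asymmetric epoxidation of a primary (E)-allylic alcohol; the D-(−)-tartrate titanium complex delivers oxygen to the face that gives the (2R,3R)-epoxide, which sets both side-chain stereocenters with the methyl groups cis.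

Step 2
Reactants: 2 [(2R,3R)-2,3-dimethyloxiran-2-yl]methanol
Product: 3 (2S,3R)-2,3-dimethyloxirane-2-carboxylic acid
Conditions: TEMPO (cat.), PhI(OAc)2 (2.2 equiv), MeCN/H2O 1:1, rt
Reagents that add atoms: water, O
Why: TEMPO/PhI(OAc)2 oxidation takes the primary alcohol through the aldehyde hydrate to the acid without touching the oxirane; the C2 descriptor changes from R to S by priority only.

Step 3
Reactants: 4 ethyl 3-oxobutanoate
Product: 5 ethyl (E)-3-{[(trifluoromethyl)sulfonyl]oxy}but-2-enoate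
Conditions: Tf2O, aq. Me4NOH, toluene, 5 °C to rt
Reagents that add atoms: trifluoromethanesulfonic anhydride, O=S(=O)(OS(=O)(=O)C(F)(F)F)C(F)(F)F
Why: Enol triflation of the non-chelated tetramethylammonium enolate, which reacts in the extended form and gives the (E)-enol triflate.

Step 4
Reactants: 5 ethyl (E)-3-{[(trifluoromethyl)sulfonyl]oxy}but-2-enoate; 6 tert-butyldimethyl(prop-2-yn-1-yloxy)silane
Product: 7 ethyl (E)-6-(TBSO)-3-methylhex-2-en-4-ynoate
Conditions: Pd(PPh3)2Cl2 (3 mol %), CuI (5 mol %), Et3N, THF, rt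
Reagents that add atoms: none
Why: Sonogashira coupling proceeds with retention of the enol triflate geometry, so the alkynyl group (C3) ends trans to the ester carbon (C6).

Step 5
Reactants: 7 ethyl (E)-6-(TBSO)-3-methylhex-2-en-4-ynoate
Product: 8 (E)-6-(TBSO)-3-methylhex-2-en-4-yn-1-ol
Conditions: iBu2AlH (2.2 equiv), CH2Cl2, −78 °C; aq. potassium sodium tartrate
Reagents that add atoms: none
Why: DIBAL-H 1,2-reduction of a conjugated ester stops cleanly at the allylic alcohol; no stereocenter is involved.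

Step 6
Reactants: 8 (E)-6-(TBSO)-3-methylhex-2-en-4-yn-1-ol
Product: 9 (E)-6-(TBSO)-3-methylhex-2-en-4-ynal
Conditions: MnO2 (excess), CH2Cl2, rt
Reagents that add atoms: none
Why: MnO2 oxidation is selective for the allylic alcohol and keeps the (E)-geometry.

Step 7
Reactants: 9 (E)-6-(TBSO)-3-methylhex-2-en-4-ynal; 10 ethynyltrimethylsilane
Product: 12 (3R,4E)-8-(TBSO)-5-methyl-1-(trimethylsilyl)oct-4-ene-1,6-diyn-3-ol, via alkynylzinc reagent 11 (not isolated)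
Conditions: (S,S)-ProPhenol (20 mol %), Me2Zn (3 equiv), Ph3P=O (40 mol %), toluene, 0 to 4 °C
Reagents that add atoms: none
Why: ProPhenol dinuclear-zinc catalysed asymmetric alkynylation of an enal; the chiral pocket delivers the alkynyl group to the Si face and sets C6 (3R here).

Step 8
Reactants: 12 (3R,4E)-8-(TBSO)-5-methyl-1-(trimethylsilyl)oct-4-ene-1,6-diyn-3-ol
Product: 13 (1S)-1-{(2R,3R)-3-[3-(TBSO)prop-1-yn-1-yl]-3-methyloxiran-2-yl}-3-(trimethylsilyl)prop-2-yn-1-ol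
Conditions: mCPBA (1.3 equiv), CH2Cl2, 0 °C
Reagents that add atoms: 3-chloroperbenzoic acid, OOC(=O)c1cccc(Cl)c1
Why: Hydroxyl-directed peracid epoxidation of the only alkene; A(1,3) strain between the cis methyl group and the carbinol substituents fixes the reactive conformer, so oxygen is delivered threo and C6 sets C4 and C5 (both R).

Step 9
Reactants: 13 (1S)-1-{(2R,3R)-3-[3-(TBSO)prop-1-yn-1-yl]-3-methyloxiran-2-yl}-3-(trimethylsilyl)prop-2-yn-1-ol
Product: 14 (1S)-1-{(2R,3R)-3-[3-(TBSO)prop-1-yn-1-yl]-3-methyloxiran-2-yl}prop-2-yn-1-ol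
Conditions: K2CO3 (0.3 equiv), MeOH, 0 °C, 30 min
Reagents that add atoms: none
Why: Base-catalysed methanolysis removes only the C-silyl group; the O-silyl ether and the oxirane are untouched under these brief conditions.

Step 10
Reactants: 14 (1S)-1-{(2R,3R)-3-[3-(TBSO)prop-1-yn-1-yl]-3-methyloxiran-2-yl}prop-2-yn-1-ol
Product: 15 (1S)-1-{(2R,3R)-3-[(1Z)-3-(TBSO)prop-1-en-1-yl]-3-methyloxiran-2-yl}prop-2-en-1-ol
Conditions: H2 (1 atm), Pd/CaCO3 poisoned with Pb(OAc)2, quinoline, EtOAc, rt, stopped after 2 equiv H2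
Reagents that add atoms: none
Why: Lindlar cis-semihydrogenation converts the terminal alkyne into the vinyl group and the internal alkyne into the (Z)-C2=C3 alkene in one operation.

Step 11
Reactants: 15 (1S)-1-{(2R,3R)-3-[(1Z)-3-(TBSO)prop-1-en-1-yl]-3-methyloxiran-2-yl}prop-2-en-1-ol; 16 2-(bromomethyl)prop-2-enoic acid
Product: 17 (1S)-1-{(2R,3R)-3-[(1Z)-3-(TBSO)prop-1-en-1-yl]-3-methyloxiran-2-yl}prop-2-en-1-yl 2-(bromomethyl)prop-2-enoate
Conditions: DCC (1.6 equiv), DMAP (10 mol %), CH2Cl2, −20 to 0 °C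
Reagents that add atoms: none
Why: Steglich esterification acylates the C6 hydroxyl with retention; low temperature and catalytic DMAP spare the allylic bromide.

Step 12
Reactants: 17 (1S)-1-{(2R,3R)-3-[(1Z)-3-(TBSO)prop-1-en-1-yl]-3-methyloxiran-2-yl}prop-2-en-1-yl 2-(bromomethyl)prop-2-enoate
Product: 18 (5S)-3-(bromomethyl)-5-{(2R,3R)-3-[(1Z)-3-(TBSO)prop-1-en-1-yl]-3-methyloxiran-2-yl}furan-2(5H)-one
Conditions: second-generation Hoveyda–Grubbs catalyst RuCl2(H2IMes)(=CH-C6H4-2-OiPr) (10 mol %), toluene (5 mM), 80 °C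
Reagents that add atoms: none
Why: Ring-closing metathesis starts at the terminal vinyl group and closes onto the 1,1-disubstituted acrylate to give the butenolide with loss of ethene; the hindered internal (Z)-alkene could only form strained rings and stays untouched.

Step 13
Reactants: 18 (5S)-3-(bromomethyl)-5-{(2R,3R)-3-[(1Z)-3-(TBSO)prop-1-en-1-yl]-3-methyloxiran-2-yl}furan-2(5H)-one; 19 2-[(4-methoxybenzyl)oxy]acetaldehyde
Product: 21 (4R,5S)-4-[(1R)-1-hydroxy-2-(PMBO)ethyl]-5-{(2R,3R)-3-[(1Z)-3-(TBSO)prop-1-en-1-yl]-3-methyloxiran-2-yl}-3-methylideneoxolan-2-one, via allylzinc bromide 20 (not isolated)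
Conditions: Zn dust (4 equiv), THF/sat. aq. NH4Cl 4:1, 0 °C to rt
Reagents that add atoms: none
Why: Zinc Barbier allylation through a closed six-membered (Zimmerman–Traxler) transition state; the allylzinc attacks through C7 on the face anti to the C6 substituent (trans lactone, C7 as in the target) with the aldehyde substituent equatorial, which gives the 8R alcohol (inverted in step 14) and moves the alkene to the exocyclic methylene.

Step 14
Reactants: 21 (4R,5S)-4-[(1R)-1-hydroxy-2-(PMBO)ethyl]-5-{(2R,3R)-3-[(1Z)-3-(TBSO)prop-1-en-1-yl]-3-methyloxiran-2-yl}-3-methylideneoxolan-2-one; 3 (2S,3R)-2,3-dimethyloxirane-2-carboxylic acid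
Product: 22 (1S)-1-[(2S,3R)-2-{(2R,3R)-3-[(1Z)-3-(TBSO)prop-1-en-1-yl]-3-methyloxiran-2-yl}-4-methylidene-5-oxooxolan-3-yl]-2-(PMBO)ethyl (2S,3R)-2,3-dimethyloxirane-2-carboxylate
Conditions: PPh3 (2.5 equiv), DIAD (2.5 equiv), toluene, 0 °C to rt
Reagents that add atoms: none
Why: Mitsunobu esterification; SN2 displacement of the alkoxyphosphonium by the carboxylate of the fairly acidic glycidic acid 3 inverts C8 to the required 8S configuration and installs the side-chain ester in the same step.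

Step 15
Reactants: 22 (1S)-1-[(2S,3R)-2-{(2R,3R)-3-[(1Z)-3-(TBSO)prop-1-en-1-yl]-3-methyloxiran-2-yl}-4-methylidene-5-oxooxolan-3-yl]-2-(PMBO)ethyl (2S,3R)-2,3-dimethyloxirane-2-carboxylate
Product: 23 (1S)-1-[(2S,3R)-2-{(2R,3R)-3-[(1Z)-3-hydroxyprop-1-en-1-yl]-3-methyloxiran-2-yl}-4-methylidene-5-oxooxolan-3-yl]-2-(PMBO)ethyl (2S,3R)-2,3-dimethyloxirane-2-carboxylate
Conditions: HF·pyridine, pyridine, THF, 0 °C to rt
Reagents that add atoms: none
Why: Buffered fluoride desilylation cleaves the primary allylic silyl ether while the oxiranes, the esters and the PMB ether survive.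

Step 16
Reactants: 23 (1S)-1-[(2S,3R)-2-{(2R,3R)-3-[(1Z)-3-hydroxyprop-1-en-1-yl]-3-methyloxiran-2-yl}-4-methylidene-5-oxooxolan-3-yl]-2-(PMBO)ethyl (2S,3R)-2,3-dimethyloxirane-2-carboxylate
Product: 24 (1S)-1-[(2S,3R)-2-{(2R,3R)-3-methyl-3-[(1Z)-3-oxoprop-1-en-1-yl]oxiran-2-yl}-4-methylidene-5-oxooxolan-3-yl]-2-(PMBO)ethyl (2S,3R)-2,3-dimethyloxirane-2-carboxylate
Conditions: Dess–Martin periodinane (1.3 equiv), NaHCO3, CH2Cl2, 0 °C, 30 min; used at once
Reagents that add atoms: none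
Why: Buffered Dess–Martin oxidation at 0 °C gives the (Z)-enal without Z to E isomerisation or oxirane opening.

Step 17
Reactants: 24 (1S)-1-[(2S,3R)-2-{(2R,3R)-3-methyl-3-[(1Z)-3-oxoprop-1-en-1-yl]oxiran-2-yl}-4-methylidene-5-oxooxolan-3-yl]-2-(PMBO)ethyl (2S,3R)-2,3-dimethyloxirane-2-carboxylate; 25 methyl (triphenyl-λ5-phosphanylidene)acetate
Product: 27 (1S)-1-[(2S,3R)-2-{(2R,3R)-3-[(1Z,3Z)-4-iodo-5-methoxy-5-oxopenta-1,3-dien-1-yl]-3-methyloxiran-2-yl}-4-methylidene-5-oxooxolan-3-yl]-2-(PMBO)ethyl (2S,3R)-2,3-dimethyloxirane-2-carboxylate, via iodo ylide 26 (not isolated)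
Conditions: 25 (1.6 equiv), N-iodosuccinimide (1.6 equiv), CH2Cl2, −20 °C, 30 min; then 24, −20 to 0 °C, dark
Reagents that add atoms: N-iodosuccinimide, O=C1CCC(=O)N1I
Why: Wittig olefination with the stabilised iodo ylide puts the ester trans to the incoming chain, so iodine is cis to C2 (the geometry needed for C10=C1) while the (Z)-C2=C3 alkene is kept.

Step 18
Reactants: 27 (1S)-1-[(2S,3R)-2-{(2R,3R)-3-[(1Z,3Z)-4-iodo-5-methoxy-5-oxopenta-1,3-dien-1-yl]-3-methyloxiran-2-yl}-4-methylidene-5-oxooxolan-3-yl]-2-(PMBO)ethyl (2S,3R)-2,3-dimethyloxirane-2-carboxylate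
Product: 28 (1S)-2-hydroxy-1-[(2S,3R)-2-{(2R,3R)-3-[(1Z,3Z)-4-iodo-5-methoxy-5-oxopenta-1,3-dien-1-yl]-3-methyloxiran-2-yl}-4-methylidene-5-oxooxolan-3-yl]ethyl (2S,3R)-2,3-dimethyloxirane-2-carboxylate
Conditions: DDQ (1.5 equiv), CH2Cl2/aq. Na2HPO4–NaH2PO4 buffer (pH 7) 10:1, 0 °C to rt
Reagents that add atoms: none
Why: Oxidative PMB ether cleavage by DDQ is neutral and leaves the electron-poor diene, the vinyl iodide and the oxiranes alone.

Step 19
Reactants: 28 (1S)-2-hydroxy-1-[(2S,3R)-2-{(2R,3R)-3-[(1Z,3Z)-4-iodo-5-methoxy-5-oxopenta-1,3-dien-1-yl]-3-methyloxiran-2-yl}-4-methylidene-5-oxooxolan-3-yl]ethyl (2S,3R)-2,3-dimethyloxirane-2-carboxylate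
Product: 29 (1S)-2-oxo-1-[(2S,3S)-2-{(2R,3R)-3-[(1Z,3Z)-4-iodo-5-methoxy-5-oxopenta-1,3-dien-1-yl]-3-methyloxiran-2-yl}-4-methylidene-5-oxooxolan-3-yl]ethyl (2S,3R)-2,3-dimethyloxirane-2-carboxylate
Conditions: Dess–Martin periodinane (1.5 equiv), NaHCO3, CH2Cl2, 0 °C; used at once
Reagents that add atoms: none
Why: Buffered Dess–Martin oxidation gives the α-acyloxy aldehyde without epimerising C8; the ring-fusion descriptor changes from 3R to 3S by priority only.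

Step 20
Reactants: 29 (1S)-2-oxo-1-[(2S,3S)-2-{(2R,3R)-3-[(1Z,3Z)-4-iodo-5-methoxy-5-oxopenta-1,3-dien-1-yl]-3-methyloxiran-2-yl}-4-methylidene-5-oxooxolan-3-yl]ethyl (2S,3R)-2,3-dimethyloxirane-2-carboxylate
Product: 30 methyl (1S,2R,4R,5Z,7E,9S,10S,11R)-10-{[(2S,3R)-2,3-dimethyloxirane-2-carbonyl]oxy}-9-hydroxy-4-methyl-12-methylidene-13-oxo-3,14-dioxatricyclo[9.3.0.0(2,4)]tetradeca-5,7-diene-8-carboxylate
Conditions: CrCl2 (15 mol %), (S)-N-[2-(4-tert-butyl-4,5-dihydrooxazol-2-yl)-6-methoxyphenyl]methanesulfonamide (17 mol %), 1,8-bis(dimethylamino)naphthalene (17 mol %), NiCl2(2,9-dimethyl-1,10-phenanthroline) (5 mol %), Mn powder (3 equiv), Cp2ZrCl2 (1.5 equiv), LiCl (2 equiv), MeCN, 2 mM by syringe pump, rt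
Reagents that add atoms: none
Why: Proposed new method: a nickel/chromium dual-catalytic Nozaki–Hiyama–Kishi ring closure in which zerovalent nickel inserts into the C10–I bond of the (Z)-α-iodo dienoate with retention, the alkenyl group passes to a trivalent chromium centre carrying the chiral oxazoline–sulfonamide ligand, and this chromium alkenyl adds in a closed, ligand-controlled transition state to the Si face of the C9 aldehyde (9S, overriding the Felkin preference of the α-acyloxy aldehyde), while Cp2ZrCl2 releases the chromium alkoxide and Mn returns chromium to the divalent state; the two cis alkenes and the trans lactone pre-organise the chain so that the 10-membered ring can only close with C9 cis to C2; the closest known reaction type is the catalytic asymmetric Nozaki–Hiyama–Kishi alkenylation of aldehydes with simple alkenyl iodides and sulfonamide ligands, together with chromium/nickel couplings of α-iodo enones, neither of which has been shown for an α-iodo-2,4-dienoate or for a 10-membered carbocycle.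

Step 21
Reactants: 30 methyl (1S,2R,4R,5Z,7E,9S,10S,11R)-10-{[(2S,3R)-2,3-dimethyloxirane-2-carbonyl]oxy}-9-hydroxy-4-methyl-12-methylidene-13-oxo-3,14-dioxatricyclo[9.3.0.0(2,4)]tetradeca-5,7-diene-8-carboxylate
Product: 31 methyl (1S,2R,4R,5Z,7E,9S,10S,11R)-9-(acetyloxy)-10-{[(2S,3R)-2,3-dimethyloxirane-2-carbonyl]oxy}-4-methyl-12-methylidene-13-oxo-3,14-dioxatricyclo[9.3.0.0(2,4)]tetradeca-5,7-diene-8-carboxylate
Conditions: Ac2O, pyridine, DMAP (5 mol %), CH2Cl2, 0 °C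
Reagents that add atoms: acetic anhydride, CC(=O)OC(C)=O
Why: DMAP-catalysed acetylation of the C9 allylic alcohol proceeds with retention and is fast enough to prevent acyl migration from C8.

**Compound list**
1 | (E)-2-methylbut-2-en-1-ol | C/C=C(\C)CO | starting material
2 | [(2R,3R)-2,3-dimethyloxiran-2-yl]methanol | OC[C@@]1(C)O[C@@H]1C | intermediate
3 | (2S,3R)-2,3-dimethyloxirane-2-carboxylic acid | OC(=O)[C@@]1(C)O[C@@H]1C | intermediate
4 | ethyl 3-oxobutanoate | CCOC(=O)CC(C)=O | starting material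
5 | ethyl (E)-3-{[(trifluoromethyl)sulfonyl]oxy}but-2-enoate | CCOC(=O)/C=C(\C)OS(=O)(=O)C(F)(F)F | intermediate
6 | tert-butyldimethyl(prop-2-yn-1-yloxy)silane | C#CCO[Si](C)(C)C(C)(C)C | starting material
7 | ethyl (E)-6-(TBSO)-3-methylhex-2-en-4-ynoate | CCOC(=O)/C=C(\C)C#CCO[Si](C)(C)C(C)(C)C | intermediate
8 | (E)-6-(TBSO)-3-methylhex-2-en-4-yn-1-ol | OC/C=C(\C)C#CCO[Si](C)(C)C(C)(C)C | intermediate
9 | (E)-6-(TBSO)-3-methylhex-2-en-4-ynal | O=C/C=C(\C)C#CCO[Si](C)(C)C(C)(C)C | intermediate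
10 | ethynyltrimethylsilane | C#C[Si](C)(C)C | starting material
11 | methyl[(trimethylsilyl)ethynyl]zinc | C[Zn]C#C[Si](C)(C)C | intermediate
12 | (3R,4E)-8-(TBSO)-5-methyl-1-(trimethylsilyl)oct-4-ene-1,6-diyn-3-ol | C[Si](C)(C)C#C[C@H](O)/C=C(\C)C#CCO[Si](C)(C)C(C)(C)C | intermediate
13 | (1S)-1-{(2R,3R)-3-[3-(TBSO)prop-1-yn-1-yl]-3-methyloxiran-2-yl}-3-(trimethylsilyl)prop-2-yn-1-ol | C[Si](C)(C)C#C[C@H](O)[C@H]1O[C@]1(C)C#CCO[Si](C)(C)C(C)(C)C | intermediate
14 | (1S)-1-{(2R,3R)-3-[3-(TBSO)prop-1-yn-1-yl]-3-methyloxiran-2-yl}prop-2-yn-1-ol | C#C[C@H](O)[C@H]1O[C@]1(C)C#CCO[Si](C)(C)C(C)(C)C | intermediate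
15 | (1S)-1-{(2R,3R)-3-[(1Z)-3-(TBSO)prop-1-en-1-yl]-3-methyloxiran-2-yl}prop-2-en-1-ol | C=C[C@H](O)[C@H]1O[C@]1(C)/C=C\CO[Si](C)(C)C(C)(C)C | intermediate
16 | 2-(bromomethyl)prop-2-enoic acid | C=C(CBr)C(=O)O | starting material
17 | (1S)-1-{(2R,3R)-3-[(1Z)-3-(TBSO)prop-1-en-1-yl]-3-methyloxiran-2-yl}prop-2-en-1-yl 2-(bromomethyl)prop-2-enoate | C=C(CBr)C(=O)O[C@@H](C=C)[C@H]1O[C@]1(C)/C=C\CO[Si](C)(C)C(C)(C)C | intermediate
18 | (5S)-3-(bromomethyl)-5-{(2R,3R)-3-[(1Z)-3-(TBSO)prop-1-en-1-yl]-3-methyloxiran-2-yl}furan-2(5H)-one | O=C1O[C@@H](C=C1CBr)[C@H]2O[C@]2(C)/C=C\CO[Si](C)(C)C(C)(C)C | intermediate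
19 | 2-[(4-methoxybenzyl)oxy]acetaldehyde | O=CCOCc1ccc(OC)cc1 | starting material
20 | bromo{[(5S)-5-{(2R,3R)-3-[(1Z)-3-(TBSO)prop-1-en-1-yl]-3-methyloxiran-2-yl}-2-oxo-2,5-dihydrofuran-3-yl]methyl}zinc | O=C1O[C@@H](C=C1C[Zn]Br)[C@H]2O[C@]2(C)/C=C\CO[Si](C)(C)C(C)(C)C | intermediate
21 | (4R,5S)-4-[(1R)-1-hydroxy-2-(PMBO)ethyl]-5-{(2R,3R)-3-[(1Z)-3-(TBSO)prop-1-en-1-yl]-3-methyloxiran-2-yl}-3-methylideneoxolan-2-one | C=C1C(=O)O[C@H]([C@H]2O[C@]2(C)/C=C\CO[Si](C)(C)C(C)(C)C)[C@H]1[C@@H](O)COCc1ccc(OC)cc1 | intermediate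
22 | (1S)-1-[(2S,3R)-2-{(2R,3R)-3-[(1Z)-3-(TBSO)prop-1-en-1-yl]-3-methyloxiran-2-yl}-4-methylidene-5-oxooxolan-3-yl]-2-(PMBO)ethyl (2S,3R)-2,3-dimethyloxirane-2-carboxylate | C=C1C(=O)O[C@H]([C@H]2O[C@]2(C)/C=C\CO[Si](C)(C)C(C)(C)C)[C@H]1[C@H](OC(=O)[C@@]1(C)O[C@@H]1C)COCc1ccc(OC)cc1 | intermediate
23 | (1S)-1-[(2S,3R)-2-{(2R,3R)-3-[(1Z)-3-hydroxyprop-1-en-1-yl]-3-methyloxiran-2-yl}-4-methylidene-5-oxooxolan-3-yl]-2-(PMBO)ethyl (2S,3R)-2,3-dimethyloxirane-2-carboxylate | C=C1C(=O)O[C@H]([C@H]2O[C@]2(C)/C=C\CO)[C@H]1[C@H](OC(=O)[C@@]1(C)O[C@@H]1C)COCc1ccc(OC)cc1 | intermediate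
24 | (1S)-1-[(2S,3R)-2-{(2R,3R)-3-methyl-3-[(1Z)-3-oxoprop-1-en-1-yl]oxiran-2-yl}-4-methylidene-5-oxooxolan-3-yl]-2-(PMBO)ethyl (2S,3R)-2,3-dimethyloxirane-2-carboxylate | C=C1C(=O)O[C@H]([C@H]2O[C@]2(C)/C=C\C=O)[C@H]1[C@H](OC(=O)[C@@]1(C)O[C@@H]1C)COCc1ccc(OC)cc1 | intermediate
25 | methyl (triphenyl-λ5-phosphanylidene)acetate | COC(=O)C=P(c1ccccc1)(c1ccccc1)c1ccccc1 | starting material
26 | methyl iodo(triphenyl-λ5-phosphanylidene)acetate | COC(=O)C(I)=P(c1ccccc1)(c1ccccc1)c1ccccc1 | intermediate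
27 | (1S)-1-[(2S,3R)-2-{(2R,3R)-3-[(1Z,3Z)-4-iodo-5-methoxy-5-oxopenta-1,3-dien-1-yl]-3-methyloxiran-2-yl}-4-methylidene-5-oxooxolan-3-yl]-2-(PMBO)ethyl (2S,3R)-2,3-dimethyloxirane-2-carboxylate | C=C1C(=O)O[C@H]([C@H]2O[C@]2(C)/C=C\C=C(/I)C(=O)OC)[C@H]1[C@H](OC(=O)[C@@]1(C)O[C@@H]1C)COCc1ccc(OC)cc1 | intermediate
28 | (1S)-2-hydroxy-1-[(2S,3R)-2-{(2R,3R)-3-[(1Z,3Z)-4-iodo-5-methoxy-5-oxopenta-1,3-dien-1-yl]-3-methyloxiran-2-yl}-4-methylidene-5-oxooxolan-3-yl]ethyl (2S,3R)-2,3-dimethyloxirane-2-carboxylate | C=C1C(=O)O[C@H]([C@H]2O[C@]2(C)/C=C\C=C(/I)C(=O)OC)[C@H]1[C@H](OC(=O)[C@@]1(C)O[C@@H]1C)CO | intermediate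
29 | (1S)-2-oxo-1-[(2S,3S)-2-{(2R,3R)-3-[(1Z,3Z)-4-iodo-5-methoxy-5-oxopenta-1,3-dien-1-yl]-3-methyloxiran-2-yl}-4-methylidene-5-oxooxolan-3-yl]ethyl (2S,3R)-2,3-dimethyloxirane-2-carboxylate | C=C1C(=O)O[C@H]([C@H]2O[C@]2(C)/C=C\C=C(/I)C(=O)OC)[C@H]1[C@H](OC(=O)[C@@]1(C)O[C@@H]1C)C=O | intermediate
30 | methyl (1S,2R,4R,5Z,7E,9S,10S,11R)-10-{[(2S,3R)-2,3-dimethyloxirane-2-carbonyl]oxy}-9-hydroxy-4-methyl-12-methylidene-13-oxo-3,14-dioxatricyclo[9.3.0.0(2,4)]tetradeca-5,7-diene-8-carboxylate | C=C1C(=O)O[C@H]2[C@H]1[C@H](OC(=O)[C@@]1(C)O[C@@H]1C)[C@@H](O)/C(C(=O)OC)=C\C=C/[C@@]1(C)O[C@H]21 | intermediate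
31 | methyl (1S,2R,4R,5Z,7E,9S,10S,11R)-9-(acetyloxy)-10-{[(2S,3R)-2,3-dimethyloxirane-2-carbonyl]oxy}-4-methyl-12-methylidene-13-oxo-3,14-dioxatricyclo[9.3.0.0(2,4)]tetradeca-5,7-diene-8-carboxylate | C=C1C(=O)O[C@H]2[C@H]1[C@H](OC(=O)[C@@]1(C)O[C@@H]1C)[C@@H](OC(C)=O)/C(C(=O)OC)=C\C=C/[C@@]1(C)O[C@H]21 | target

**Totals and risks**
Total step count: 21 (steps 1–2 make acid 3; steps 3–21 are the main line).
Longest linear sequence: 19 steps (ethyl 3-oxobutanoate 4 to target 31, steps 3–21).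

Three steps most likely to fail:

Step 12 (metathesis of the bromomethyl acrylate; the allylic bromide and the 1,1-disubstituted acrylate may stall the catalyst). The fallback sets out from alcohol 15 and comes back at bromide 18; it carries no halide through the metathesis and installs bromine afterwards. Alcohol 15 is esterified with 2-{[(4-methoxybenzyl)oxy]methyl}prop-2-enoic acid (DCC, catalytic DMAP) to the PMB-oxymethyl acrylate ester F1. Ring-closing metathesis with the second-generation Hoveyda–Grubbs catalyst gives the 3-(PMB-oxymethyl)butenolide F2. DDQ in buffered CH2Cl2 frees the 3-(hydroxymethyl)butenolide F3, and CBr4/PPh3 at 0 °C converts it into 18.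

Step 14 (Mitsunobu inversion with a hindered α-quaternary acid on a hindered secondary alcohol; elimination or low conversion is possible). The fallback sets out from alcohol 21 and comes back at ester 22; it separates inversion from acylation. Mitsunobu reaction of 21 with formic acid (PPh3, DIAD) gives the inverted 8S formate F4. Brief treatment with KHCO3 in aqueous methanol at 0 °C frees the 8S alcohol F5, which is esterified with acid 3 under retention (DCC, DMAP) to give 22.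

Step 20 (the proposed new ring closure; risks are poor turnover with the α-iodo dienoate, oligomerisation, or insufficient ligand control at C9). The fallback uses known chemistry, sets out from aldehyde 29 and comes back at alcohol 30. Ring closure under established stoichiometric Nozaki–Hiyama–Kishi conditions (excess CrCl2, catalytic NiCl2, DMSO/THF, high dilution) gives the macrocycle as a C9 epimer mixture in which the Felkin-type 9R alcohol F6 is expected to dominate alongside 30. The whole mixture is oxidised with Dess–Martin periodinane to the C9 ketone F7. Corey–Bakshi–Shibata reduction with (S)-2-methyl-CBS-oxazaborolidine and catecholborane at −78 °C, the alkenyl group acting as the large substituent, returns the 9S alcohol 30.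

**Further compounds**
F1 | step 12 | (1S)-1-{(2R,3R)-3-[(1Z)-3-(TBSO)prop-1-en-1-yl]-3-methyloxiran-2-yl}prop-2-en-1-yl 2-[(PMBO)methyl]prop-2-enoate | C=C(COCc1ccc(OC)cc1)C(=O)O[C@@H](C=C)[C@H]1O[C@]1(C)/C=C\CO[Si](C)(C)C(C)(C)C
F2 | step 12 | (5S)-3-[(PMBO)methyl]-5-{(2R,3R)-3-[(1Z)-3-(TBSO)prop-1-en-1-yl]-3-methyloxiran-2-yl}furan-2(5H)-one | O=C1O[C@@H](C=C1COCc3ccc(OC)cc3)[C@H]2O[C@]2(C)/C=C\CO[Si](C)(C)C(C)(C)C
F3 | step 12 | (5S)-3-(hydroxymethyl)-5-{(2R,3R)-3-[(1Z)-3-(TBSO)prop-1-en-1-yl]-3-methyloxiran-2-yl}furan-2(5H)-one | O=C1O[C@@H](C=C1CO)[C@H]2O[C@]2(C)/C=C\CO[Si](C)(C)C(C)(C)C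
F4 | step 14 | (1S)-1-[(2S,3R)-2-{(2R,3R)-3-[(1Z)-3-(TBSO)prop-1-en-1-yl]-3-methyloxiran-2-yl}-4-methylidene-5-oxooxolan-3-yl]-2-(PMBO)ethyl formate | C=C1C(=O)O[C@H]([C@H]2O[C@]2(C)/C=C\CO[Si](C)(C)C(C)(C)C)[C@H]1[C@H](OC=O)COCc1ccc(OC)cc1
F5 | step 14 | (4R,5S)-4-[(1S)-1-hydroxy-2-(PMBO)ethyl]-5-{(2R,3R)-3-[(1Z)-3-(TBSO)prop-1-en-1-yl]-3-methyloxiran-2-yl}-3-methylideneoxolan-2-one | C=C1C(=O)O[C@H]([C@H]2O[C@]2(C)/C=C\CO[Si](C)(C)C(C)(C)C)[C@H]1[C@H](O)COCc1ccc(OC)cc1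
F6 | step 20 | methyl (1S,2R,4R,5Z,7E,9R,10S,11R)-10-{[(2S,3R)-2,3-dimethyloxirane-2-carbonyl]oxy}-9-hydroxy-4-methyl-12-methylidene-13-oxo-3,14-dioxatricyclo[9.3.0.0(2,4)]tetradeca-5,7-diene-8-carboxylate | C=C1C(=O)O[C@H]2[C@H]1[C@H](OC(=O)[C@@]1(C)O[C@@H]1C)[C@H](O)/C(C(=O)OC)=C\C=C/[C@@]1(C)O[C@H]21
F7 | step 20 | methyl (1S,2R,4R,5Z,7E,10S,11S)-10-{[(2S,3R)-2,3-dimethyloxirane-2-carbonyl]oxy}-4-methyl-12-methylidene-9,13-dioxo-3,14-dioxatricyclo[9.3.0.0(2,4)]tetradeca-5,7-diene-8-carboxylate | C=C1C(=O)O[C@H]2[C@H]1[C@H](OC(=O)[C@@]1(C)O[C@@H]1C)C(=O)/C(C(=O)OC)=C\C=C/[C@@]1(C)O[C@H]21
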